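**Plan**

- Retrosynthesis: the four O–benzyl bonds and the C6 benzylic CH2 (masked as a C6 aroyl carbonyl) are unmasked last; ring A is then cut at C4–C5 and C6–C1.
- Enabling feature: in ring A (C1 OMe, C2 H, C3 OH, C4 4-hydroxybenzyl, C5 CH2CH2–ring B, C6 4-hydroxybenzyl) the meta O,O pattern at C1/C3 lets C1–C4 come from a 1,1-dimethoxy-3-siloxy-1,3-diene and C5–C6 from an alkyne whose C6 substituent is a ketone.
- Ynone arm: cut at the acyl–alkynyl bond (acylative Sonogashira), the ring B aryl–CH2CH2 bond (Negishi) and the ring B aryl–CH2Ar bond (aryllithium plus aldehyde, then deoxygenation), back to 3,5-dibromophenol.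
- Diene arm: cut at O–Si and at the acyl–vinyl bond (acylation of 1,1-dimethoxyethene by an arylpropanoyl chloride), back to 3-(4-hydroxyphenyl)propanoic acid.
- Forward: ring B is elaborated first and the diene is made separately. Ring A is the only ring built (Diels–Alder, then aromatisation), followed by C=O to CH2 and debenzylation.
- Stereochemistry: the target is achiral. The carbinol and cycloadduct centres formed on the way are racemic and are erased; the (Z) enol ether geometry only serves diene reactivity.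

Key step: step 10

Remark: (4-bromobut-1-yn-1-yl)trimethylsilane and 4-(benzyloxy)benzoyl chloride are assumed to be purchasable; ring A atom labels C1–C6 are those of the plan.

**Route**

Step 1
Reactants: 1 3,5-dibromophenol
Product: 2 1-(benzyloxy)-3,5-dibromobenzene
Conditions: BnBr, K2CO3, acetone, reflux
Reagents that add atoms: benzyl bromide, BrCc1ccccc1
Why: Williamson ether synthesis, in which the phenoxide formed with K2CO3 displaces bromide from benzyl bromide by SN2 while the aryl bromides stay inert.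

Step 2
Reactants: 2 1-(benzyloxy)-3,5-dibromobenzene; 3 4-(benzyloxy)benzaldehyde
Product: 5 (3-(benzyloxy)-5-bromophenyl)(4-(benzyloxy)phenyl)methanol (racemic), via aryllithium 4 (not isolated)
Conditions: n-BuLi (1.0 equiv), Et2O, −78 °C; then 3, −78 to 0 °C; H2O
Reagents that add atoms: none
Why: Bromine–lithium exchange with one equivalent of n-BuLi should stop at the monolithium stage because the first carbanion deactivates the ring towards a second exchange, and aryllithium 4 then undergoes 1,2-addition to the aldehyde; the new carbinol centre is racemic and is removed in step 3.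

Step 3
Reactants: 5 (3-(benzyloxy)-5-bromophenyl)(4-(benzyloxy)phenyl)methanol
Product: 6 1-(benzyloxy)-3-(4-(benzyloxy)benzyl)-5-bromobenzene
Conditions: Et3SiH, CF3CO2H, CH2Cl2, 0 °C
Reagents that add atoms: none
Why: Ionic hydrogenation, in which acid ionises the diarylcarbinol to a cation stabilised by the para-benzyloxy ring and Et3SiH delivers hydride, the aryl bromide and benzyl ethers tolerating the brief cold exposure to acid.

Step 4
Reactants: 6 1-(benzyloxy)-3-(4-(benzyloxy)benzyl)-5-bromobenzene; 7 (4-bromobut-1-yn-1-yl)trimethylsilane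
Product: 9 (4-(3-(benzyloxy)-5-(4-(benzyloxy)benzyl)phenyl)but-1-yn-1-yl)trimethylsilane, via alkylzinc bromide 8 (not isolated)
Conditions: 7, activated Zn dust, LiCl, THF, 50 °C; then 6, Pd(OAc)2 (2 mol %), SPhos (2-dicyclohexylphosphino-2',6'-dimethoxybiphenyl, 4 mol %), THF, rt to 50 °C
Reagents that add atoms: none
Why: Negishi coupling, in which LiCl-assisted zinc insertion into the primary bromide gives alkylzinc 8 that transmetalates to the arylpalladium bromide formed from 6 and zerovalent palladium, the bulky biaryl phosphine making reductive elimination faster than β-hydride elimination and the silyl cap keeping the alkyne out of the chemistry.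

Step 5
Reactants: 9 (4-(3-(benzyloxy)-5-(4-(benzyloxy)benzyl)phenyl)but-1-yn-1-yl)trimethylsilane
Product: 10 1-(benzyloxy)-3-(4-(benzyloxy)benzyl)-5-(but-3-yn-1-yl)benzene
Conditions: K2CO3, MeOH/THF, rt
Reagents that add atoms: none
Why: Protodesilylation of the alkynylsilane by methoxide (attack at silicon, protonation of the acetylide by methanol) is selective for the C(sp)–Si bond and leaves the benzyl ethers alone.

Step 6
Reactants: 10 1-(benzyloxy)-3-(4-(benzyloxy)benzyl)-5-(but-3-yn-1-yl)benzene; 11 4-(benzyloxy)benzoyl chloride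
Product: 12 5-(3-(benzyloxy)-5-(4-(benzyloxy)benzyl)phenyl)-1-(4-(benzyloxy)phenyl)pent-2-yn-1-one
Conditions: PdCl2(PPh3)2 (2 mol %), CuI (4 mol %), Et3N (1.2 equiv), THF, rt
Reagents that add atoms: none
Why: Acylative Sonogashira coupling, in which the aroyl chloride adds oxidatively to zerovalent palladium, the copper acetylide transmetalates and reductive elimination gives the conjugated ynone, the near-stoichiometric amine limiting alkyne-to-allene isomerisation.

Step 7
Reactants: 13 3-(4-hydroxyphenyl)propanoic acid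
Product: 15 3-(4-(benzyloxy)phenyl)propanoic acid, via benzyl ester 14 (not isolated)
Conditions: BnBr (2.2 equiv), K2CO3, DMF, 60 °C; then NaOH, H2O/MeOH, 60 °C; then HCl (pH 2)
Reagents that add atoms: benzyl bromide, BrCc1ccccc1
Why: Double Williamson benzylation of phenoxide and carboxylate followed by saponification of the benzyl ester in the same flask leaves only the phenolic benzyl ether, since aryl benzyl ethers are stable to hydroxide.

Step 8
Reactants: 15 3-(4-(benzyloxy)phenyl)propanoic acid; 16 1,1-dimethoxyethene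
Product: 18 5-(4-(benzyloxy)phenyl)-1,1-dimethoxypent-1-en-3-one, via acid chloride 17 (not isolated)
Conditions: (COCl)2, DMF (cat.), CH2Cl2, 0 °C to rt, evaporate; then 16 (2 equiv), Et3N, Et2O, 0 °C to rt
Reagents that add atoms: none
Why: C-Acylation of a ketene acetal, in which the acid chloride is attacked by the nucleophilic CH2 carbon of 16 and Et3N removes HCl from the oxocarbenium adduct to give the push–pull β,β-dimethoxy enone.

Step 9
Reactants: 18 5-(4-(benzyloxy)phenyl)-1,1-dimethoxypent-1-en-3-one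
Product: 19 (Z)-((5-(4-(benzyloxy)phenyl)-1,1-dimethoxypenta-1,3-dien-3-yl)oxy)trimethylsilane
Conditions: Me3SiCl, Et3N, ZnCl2 (cat.), toluene, 40 °C; filtered and concentrated under N2, used crude
Reagents that add atoms: chlorotrimethylsilane, C[Si](C)(C)Cl
Why: Soft enolisation and O-silylation at C4, the only enolisable position, under equilibrating conditions should favour the (Z)-silyl enol ether, which places the arylmethyl group on the outside of the s-cis diene.

Step 10
Reactants: 12 5-(3-(benzyloxy)-5-(4-(benzyloxy)benzyl)phenyl)-1-(4-(benzyloxy)phenyl)pent-2-yn-1-one; 19 (Z)-((5-(4-(benzyloxy)phenyl)-1,1-dimethoxypenta-1,3-dien-3-yl)oxy)trimethylsilane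
Product: 22 (4-(benzyloxy)phenyl)(2-(3-(benzyloxy)-5-(4-(benzyloxy)benzyl)phenethyl)-3-(4-(benzyloxy)benzyl)-4-hydroxy-6-methoxyphenyl)methanone, via cyclohexadiene cycloadduct 20 (not isolated), via aryl trimethylsilyl ether 21 (not isolated)
Conditions: 19 (2 equiv), toluene, 110 °C, sealed tube; then 1 M HCl, THF, rt
Reagents that add atoms: none
Why: A normal-electron-demand Diels–Alder reaction between the doubly donor-activated diene 19 and the acceptor alkyne 12 should pass through an asynchronous transition state in which the C4–C5 bond (nucleophilic diene terminus to the ynone β-carbon) runs ahead of the C6–C1 bond, giving 1,4-cyclohexadiene 20 with a dimethyl ketal at C1 and a silyl enol ether at C3. The closest known reaction type is the cycloaddition of 1,1-dialkoxy-3-siloxybutadienes with acetylenic ketones and esters, which gives resorcinol monomethyl ethers after aromatisation. Ring A is closed as a six-membered carbocycle by this intermolecular (4+2) cycloaddition, both ring bonds being made in one operation, and 1,4-elimination of methanol (C1–OMe together with the doubly allylic C4–H) then aromatises 20 to 21, whose silyl ether is cleaved by dilute acid to the C3 phenol. No stereocentre remains, since the C4 centre of 20 is formed as a racemate and is erased on aromatisation. The step needs regioselectivity, which the matched polarisation secures (largest HOMO coefficient on diene C4, largest LUMO coefficient on the ynone β-carbon), and an accessible s-cis diene, which the (Z) enol ether geometry provides. C1 keeps exactly one methoxy group because it carries two and loses one, while the C3 oxygen is retained as the phenol.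

Step 11
Reactants: 22 (4-(benzyloxy)phenyl)(2-(3-(benzyloxy)-5-(4-(benzyloxy)benzyl)phenethyl)-3-(4-(benzyloxy)benzyl)-4-hydroxy-6-methoxyphenyl)methanone
Product: 23 3-(3-(benzyloxy)-5-(4-(benzyloxy)benzyl)phenethyl)-2,4-bis(4-(benzyloxy)benzyl)-5-methoxyphenol
Conditions: Et3SiH (5 equiv), CF3CO2H, CH2Cl2, 0 °C to rt
Reagents that add atoms: none
Why: Ionic hydrogenation of a diaryl ketone, in which protonation and hydride transfer give the diarylcarbinol that ionises to a cation stabilised by the para-benzyloxyphenyl ring and the ortho-methoxy/para-hydroxy pattern of ring A and takes up a second hydride, the excess silane also intercepting any benzyl cation released from the ethers.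

Step 12
Reactants: 23 3-(3-(benzyloxy)-5-(4-(benzyloxy)benzyl)phenethyl)-2,4-bis(4-(benzyloxy)benzyl)-5-methoxyphenol
Product: 24 3-(3-hydroxy-5-(4-hydroxybenzyl)phenethyl)-2,4-bis(4-hydroxybenzyl)-5-methoxyphenol (CNP0204120.0)
Conditions: H2 (1 atm), 10% Pd/C, EtOAc/MeOH, rt
Reagents that add atoms: none
Why: Hydrogenolysis of the four aryl benzyl ethers on palladium frees the phenols, whereas the aryl methyl ether and the diarylmethane C–C bonds are not cleaved under these conditions.

**Compound list**

1 | 3,5-dibromophenol | Oc1cc(Br)cc(Br)c1 | starting material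
2 | 1-(benzyloxy)-3,5-dibromobenzene | Brc1cc(Br)cc(OCc2ccccc2)c1 | intermediate
3 | 4-(benzyloxy)benzaldehyde | O=Cc1ccc(OCc2ccccc2)cc1 | starting material
4 | (3-(benzyloxy)-5-bromophenyl)lithium (not isolated) | [Li]c1cc(Br)cc(OCc2ccccc2)c1 | intermediate
5 | (3-(benzyloxy)-5-bromophenyl)(4-(benzyloxy)phenyl)methanol, racemic | OC(c1ccc(OCc2ccccc2)cc1)c1cc(Br)cc(OCc2ccccc2)c1 | intermediate
6 | 1-(benzyloxy)-3-(4-(benzyloxy)benzyl)-5-bromobenzene | Brc1cc(Cc2ccc(OCc3ccccc3)cc2)cc(OCc2ccccc2)c1 | intermediate
7 | (4-bromobut-1-yn-1-yl)trimethylsilane | C[Si](C)(C)C#CCCBr | starting material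
8 | (4-(trimethylsilyl)but-3-yn-1-yl)zinc bromide (not isolated) | C[Si](C)(C)C#CCC[Zn]Br | intermediate
9 | (4-(3-(benzyloxy)-5-(4-(benzyloxy)benzyl)phenyl)but-1-yn-1-yl)trimethylsilane | C[Si](C)(C)C#CCCc1cc(OCc2ccccc2)cc(Cc2ccc(OCc3ccccc3)cc2)c1 | intermediate
10 | 1-(benzyloxy)-3-(4-(benzyloxy)benzyl)-5-(but-3-yn-1-yl)benzene | C#CCCc1cc(OCc2ccccc2)cc(Cc2ccc(OCc3ccccc3)cc2)c1 | intermediate
11 | 4-(benzyloxy)benzoyl chloride | O=C(Cl)c1ccc(OCc2ccccc2)cc1 | starting material
12 | 5-(3-(benzyloxy)-5-(4-(benzyloxy)benzyl)phenyl)-1-(4-(benzyloxy)phenyl)pent-2-yn-1-one | O=C(C#CCCc1cc(OCc2ccccc2)cc(Cc2ccc(OCc3ccccc3)cc2)c1)c1ccc(OCc2ccccc2)cc1 | intermediate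
13 | 3-(4-hydroxyphenyl)propanoic acid | O=C(O)CCc1ccc(O)cc1 | starting material
14 | benzyl 3-(4-(benzyloxy)phenyl)propanoate (not isolated) | O=C(CCc1ccc(OCc2ccccc2)cc1)OCc1ccccc1 | intermediate
15 | 3-(4-(benzyloxy)phenyl)propanoic acid | O=C(O)CCc1ccc(OCc2ccccc2)cc1 | intermediate
16 | 1,1-dimethoxyethene | C=C(OC)OC | starting material
17 | 3-(4-(benzyloxy)phenyl)propanoyl chloride (not isolated) | O=C(Cl)CCc1ccc(OCc2ccccc2)cc1 | intermediate
18 | 5-(4-(benzyloxy)phenyl)-1,1-dimethoxypent-1-en-3-one | COC(OC)=CC(=O)CCc1ccc(OCc2ccccc2)cc1 | intermediate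
19 | (Z)-((5-(4-(benzyloxy)phenyl)-1,1-dimethoxypenta-1,3-dien-3-yl)oxy)trimethylsilane | COC(OC)=C/C(O[Si](C)(C)C)=C/Cc1ccc(OCc2ccccc2)cc1 | intermediate
20 | cyclohexa-1,4-diene cycloadduct, racemic at C4 (C1 dimethyl ketal, C3 OSiMe3, C4 4-(benzyloxy)benzyl, C5 ring B ethyl chain, C6 4-(benzyloxy)benzoyl; not isolated) | COC1(OC)C=C(O[Si](C)(C)C)C(Cc2ccc(OCc3ccccc3)cc2)C(CCc2cc(OCc3ccccc3)cc(Cc3ccc(OCc4ccccc4)cc3)c2)=C1C(=O)c1ccc(OCc2ccccc2)cc1 | intermediate
21 | trimethylsilyl ether of phenol 22 (not isolated) | COc1cc(O[Si](C)(C)C)c(Cc2ccc(OCc3ccccc3)cc2)c(CCc2cc(OCc3ccccc3)cc(Cc3ccc(OCc4ccccc4)cc3)c2)c1C(=O)c1ccc(OCc2ccccc2)cc1 | intermediate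
22 | (4-(benzyloxy)phenyl)(2-(3-(benzyloxy)-5-(4-(benzyloxy)benzyl)phenethyl)-3-(4-(benzyloxy)benzyl)-4-hydroxy-6-methoxyphenyl)methanone | COc1cc(O)c(Cc2ccc(OCc3ccccc3)cc2)c(CCc2cc(OCc3ccccc3)cc(Cc3ccc(OCc4ccccc4)cc3)c2)c1C(=O)c1ccc(OCc2ccccc2)cc1 | intermediate
23 | 3-(3-(benzyloxy)-5-(4-(benzyloxy)benzyl)phenethyl)-2,4-bis(4-(benzyloxy)benzyl)-5-methoxyphenol | COc1cc(O)c(Cc2ccc(OCc3ccccc3)cc2)c(CCc2cc(OCc3ccccc3)cc(Cc3ccc(OCc4ccccc4)cc3)c2)c1Cc1ccc(OCc2ccccc2)cc1 | intermediate
24 | 3-(3-hydroxy-5-(4-hydroxybenzyl)phenethyl)-2,4-bis(4-hydroxybenzyl)-5-methoxyphenol (CNP0204120.0) | COc1cc(O)c(Cc2ccc(O)cc2)c(CCc2cc(O)cc(Cc3ccc(O)cc3)c2)c1Cc1ccc(O)cc1 | target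

**Step count**

Total steps: 12. Longest linear sequence: 9 steps (steps 1–6, 10, 11, 12).

**Steps most likely to fail**

1. Step 10 (key step). The bond between the substituted diene terminus C4 and the β-alkyl alkyne carbon may form too slowly, so that desilylation or hydrolysis of the ketene acetal diene overtakes cycloaddition, or methanol loss may stay incomplete. The fallback keeps the same ring A disconnection but uses a smaller, more electrophilic dienophile; it sets out from alkyne 10 and diene 19 and comes back to the route at 23. Alkyne 10 is deprotonated with n-BuLi in THF at −78 °C to the lithium acetylide F1, which is formylated with DMF and worked up with water to give 5-(3-(benzyloxy)-5-(4-(benzyloxy)benzyl)phenyl)pent-2-ynal F2. F2 and 19 in toluene at 60–80 °C should give the cyclohexadiene carbaldehyde cycloadduct F3, which loses methanol to the aryl trimethylsilyl ether aldehyde F4; dilute HCl then gives 2-(3-(benzyloxy)-5-(4-(benzyloxy)benzyl)phenethyl)-3-(4-(benzyloxy)benzyl)-4-hydroxy-6-methoxybenzaldehyde F5. Commercial 4-BnOC6H4MgBr (2.5 equiv, one consumed by the phenol) in THF at 0 °C adds to F5 to give the racemic diarylcarbinol F6. Et3SiH/CF3CO2H in CH2Cl2 at 0 °C reduces F6 to 23, so no hindered ketone has to be deoxygenated.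

2. Step 8. Et3N may dehydrohalogenate the enolisable acid chloride 17 to a ketene that dimerises or adds (2+2) to the ketene acetal, and the β,β-dimethoxy enone may hydrolyse to a β-keto ester during isolation. The fallback builds the same enone by forming the C4–C5 bond instead; it sets out from 16 and comes back at 18. Acylation of 16 with acetyl chloride and Et3N in Et2O gives 4,4-dimethoxybut-3-en-2-one F7. Kinetic deprotonation of F7 at the methyl group with LiN(i-Pr)2 in THF at −78 °C gives lithium 4,4-dimethoxybuta-1,3-dien-2-olate F8, which is alkylated with 4-(benzyloxy)benzyl bromide (α′-alkylation of a vinylogous ester enolate) to give 18.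

3. Step 11. Deoxygenation at the di-ortho-substituted carbonyl may stall at the carbinol or its trifluoroacetate, and the acid may cleave benzyl ethers with benzyl transfer onto the electron-rich rings. The fallback replaces ionic hydride transfer by heterogeneous hydrogenolysis and merges the last two steps; it sets out from 22 and comes back at target 24. H2 (4 atm) over Pd(OH)2/C in AcOH with a little HCl at 50 °C should cleave the four benzyl ethers and hydrogenolyse the diaryl ketone through its carbinol to the CH2 group in one operation; no new compound is isolated on this way (F0).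

**Further compounds**

F1 | step 10 | (4-(3-(benzyloxy)-5-(4-(benzyloxy)benzyl)phenyl)but-1-yn-1-yl)lithium | [Li]C#CCCc1cc(OCc2ccccc2)cc(Cc2ccc(OCc3ccccc3)cc2)c1
F2 | step 10 | 5-(3-(benzyloxy)-5-(4-(benzyloxy)benzyl)phenyl)pent-2-ynal | O=CC#CCCc1cc(OCc2ccccc2)cc(Cc2ccc(OCc3ccccc3)cc2)c1
F3 | step 10 | cyclohexa-1,4-diene carbaldehyde cycloadduct, racemic at C4 (C1 dimethyl ketal, C3 OSiMe3, C4 4-(benzyloxy)benzyl, C5 ring B ethyl chain, C6 CHO) | COC1(OC)C=C(O[Si](C)(C)C)C(Cc2ccc(OCc3ccccc3)cc2)C(CCc2cc(OCc3ccccc3)cc(Cc3ccc(OCc4ccccc4)cc3)c2)=C1C=O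
F4 | step 10 | 2-(3-(benzyloxy)-5-(4-(benzyloxy)benzyl)phenethyl)-3-(4-(benzyloxy)benzyl)-6-methoxy-4-((trimethylsilyl)oxy)benzaldehyde | COc1cc(O[Si](C)(C)C)c(Cc2ccc(OCc3ccccc3)cc2)c(CCc2cc(OCc3ccccc3)cc(Cc3ccc(OCc4ccccc4)cc3)c2)c1C=O
F5 | step 10 | 2-(3-(benzyloxy)-5-(4-(benzyloxy)benzyl)phenethyl)-3-(4-(benzyloxy)benzyl)-4-hydroxy-6-methoxybenzaldehyde | COc1cc(O)c(Cc2ccc(OCc3ccccc3)cc2)c(CCc2cc(OCc3ccccc3)cc(Cc3ccc(OCc4ccccc4)cc3)c2)c1C=O
F6 | step 10 | 3-(3-(benzyloxy)-5-(4-(benzyloxy)benzyl)phenethyl)-2-(4-(benzyloxy)benzyl)-4-((4-(benzyloxy)phenyl)(hydroxy)methyl)-5-methoxyphenol, racemic | COc1cc(O)c(Cc2ccc(OCc3ccccc3)cc2)c(CCc2cc(OCc3ccccc3)cc(Cc3ccc(OCc4ccccc4)cc3)c2)c1C(O)c1ccc(OCc2ccccc2)cc1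
F7 | step 8 | 4,4-dimethoxybut-3-en-2-one | COC(OC)=CC(C)=O
F8 | step 8 | lithium 4,4-dimethoxybuta-1,3-dien-2-olate | [Li]OC(=C)C=C(OC)OC
F0 | step 11 | none | none
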